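**Plan** (eudesmane numbering: ring A = C1–C5, C10; ring B = C5–C10; C14 = CH3 on C10; C15 = CH2O on C4; C11–C13 = acrylate on C7)

1. Retrosynthesis: cut the C15–O ester (p-coumaric acid), then C11–C12 (alkyne methoxycarbonylation) and C11≡C13 (ester to alkyne), then C4–C15 (enol triflate of a C4 ketone), then in one operation C10–CH3 and the ring B bond C5–C6.
2. Enabling feature: with C4 of ring A as a ketone, C10 is the β-carbon of an enone and C5 its α-carbon. C6 is the CH2 end of a 2-substituted acrylate on C7, three atoms (C9, C8, C7) from C10, so the enolate made by methyl addition at C10 closes ring B through C5–C6.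
3. Forward: ring A is bought as 3-ethoxycyclohexenone and the C9–C6 chain is attached (steps 1–3); step 4 builds C10 and ring B; steps 5–6 turn the C4 ketone into C3=C4–CH2OH; steps 7–8 turn the C7 ester into the acrylate; step 9 adds the coumarate.
4. Stereochemistry: C10 comes from the chiral copper catalyst; C5 and C7, both α to C=O after ring closure, are set by base equilibration to the trans-decalin with the equatorial C7 ester. Later steps leave all three untouched, except that C7 passes once through an aldehyde (step 7).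

Key step: step 4

Assumption: the sense of induction of the chiral phosphoramidite P* (2,2'-biphenol phosphoramidite of bis[(S)-1-(naphthalen-2-yl)ethyl]amine, or its mirror image) is taken by analogy with simple 3-alkylcyclohex-2-enones; the antipode that gives the (R)-configured quaternary carbon is used.

**Step 1**
Reactants: 1 3-ethoxycyclohex-2-en-1-one; 2 (4-bromobut-1-yn-1-yl)trimethylsilane
Product: 5 3-[4-(trimethylsilyl)but-3-yn-1-yl]cyclohex-2-en-1-one, via Grignard reagent 3 (not isolated), via tertiary allylic alcohol 4 (not isolated)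
Conditions: 2, Mg, THF, 40 °C; then 1, 0 °C to rt; then 1 M HCl, rt
Reagents that add atoms: water, O
Why: Stork–Danheiser sequence: Grignard reagent 3 adds 1,2 to the vinylogous ester and aqueous acid hydrolyses the enol ether and eliminates water from 4, which moves the carbonyl and leaves the chain on the β-carbon (the future C10); no stereocentre is formed.

**Step 2**
Reactants: 5 3-[4-(trimethylsilyl)but-3-yn-1-yl]cyclohex-2-en-1-one
Product: 6 3-(but-3-yn-1-yl)cyclohex-2-en-1-one
Conditions: K2CO3 (0.2 equiv), MeOH, rt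
Reagents that add atoms: none
Why: Carbonate-catalysed methanolysis of the C(sp)–Si bond (protodesilylation of an alkynylsilane) frees the terminal alkyne without touching the enone.

**Step 3**
Reactants: 6 3-(but-3-yn-1-yl)cyclohex-2-en-1-one
Product: 7 methyl 2-methylidene-4-(3-oxocyclohex-1-en-1-yl)butanoate
Conditions: Pd(OAc)2 (1 mol %), 2-(diphenylphosphino)pyridine (4 mol %), MeSO3H (5 mol %), CO (20 bar), MeOH, 45 °C
Reagents that add atoms: carbon monoxide, [C-]#[O+]; methanol, CO
Why: Markovnikov hydro-methoxycarbonylation of a terminal alkyne by a cationic palladium hydride with a pyridylphosphine ligand puts CO2CH3 on the internal carbon and gives the 2-substituted acrylate, whose CH2 end is the future C6; the enone does not insert under these conditions.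

**Step 4**
Reactants: 7 methyl 2-methylidene-4-(3-oxocyclohex-1-en-1-yl)butanoate
Product: 10 methyl (2R,4aR,8aR)-4a-methyl-8-oxodecahydronaphthalene-2-carboxylate (trans-fused; H5 α, 10-CH3 β, 7-CO2CH3 β equatorial), via dimethylaluminium enolate 8 (not isolated), via open-chain keto acrylate 9 (not isolated)
Conditions: AlMe3 (1.4 equiv), Cu(O2CC4H3S) (copper thiophene-2-carboxylate, monovalent copper, 5 mol %), phosphoramidite P* (10 mol %), Et2O, −30 °C; then MeOH, NaOMe (2 equiv), −30 °C to rt, then 45 °C; 1 M HCl work-up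
Reagents that add atoms: trimethylaluminium, C[Al](C)C
Why: The Cu–phosphoramidite complex transfers CH3 from AlMe3 to C10, the β-carbon of the ring A enone, giving the C4–O–Al enolate 8; methanol/methoxide frees ketone 9, whose C5 enolate adds to C6, the CH2 end of the acrylate on C7, and the ester enolate is protonated at C7. The closest known reaction type is the copper-catalysed asymmetric conjugate addition of a trialkylaluminium to a 3-substituted cyclohex-2-enone, run in one pot with a base-mediated intramolecular Michael addition of the ketone to a tethered acrylate. Ring B (C5–C6–C7–C8–C9–C10) closes by the C5–C6 bond in the 6-(enolexo)-endo-trig mode; the C3 enolate could reach C6 only through an eight-membered ring, so the regiochemistry of enolisation needs no control. C10 is set by the catalyst, which selects the enone face; C5 and C7 are each α to a carbonyl in the product and should be equilibrated by methoxide to the trans-fused decalone (H5 anti to the C10 methyl) with the C7 ester equatorial, the lowest-energy of the four diastereomers. The step needs methyl to go to the enone and not to the acrylate: the ketone binds AlMe3 much more strongly than the ester and a 2-alkylacrylate is a poor acceptor for the methylcopper species, while it remains reactive enough for the intramolecular enolate. Methyl addition is irreversible, so the retro-Michael/Michael and enolisation equilibria that settle C5 and C7 cannot erode the configuration at C10.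

**Step 5**
Reactants: 10 methyl (2R,4aR,8aR)-4a-methyl-8-oxodecahydronaphthalene-2-carboxylate
Product: 11 methyl (2R,4aR,8aR)-4a-methyl-8-[(trifluoromethanesulfonyl)oxy]-1,2,3,4,4a,5,6,8a-octahydronaphthalene-2-carboxylate
Conditions: KN(SiMe3)2 (1.1 equiv), THF, −78 °C; then PhNTf2, −78 to 0 °C
Reagents that add atoms: N-phenylbis(trifluoromethanesulfonimide), O=S(=O)(N(c1ccccc1)S(=O)(=O)C(F)(F)F)C(F)(F)F
Why: Kinetic deprotonation by the hindered amide takes a proton from the C3 methylene and not from the tertiary C5–H next to the quaternary carbon or from the less acidic C7–H of the ester, and O-sulfonylation (enol triflate formation) then fixes the double bond at C3=C4 and leaves C5 unable to epimerise.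

**Step 6**
Reactants: 11 methyl (2R,4aR,8aR)-4a-methyl-8-[(trifluoromethanesulfonyl)oxy]-1,2,3,4,4a,5,6,8a-octahydronaphthalene-2-carboxylate
Product: 12 methyl (2R,4aR,8aR)-8-(hydroxymethyl)-4a-methyl-1,2,3,4,4a,5,6,8a-octahydronaphthalene-2-carboxylate
Conditions: Pd(PPh3)4 (5 mol %), LiCl (3 equiv), Bu3SnCH2OH (1.5 equiv), 1,4-dioxane, 100 °C
Reagents that add atoms: (tributylstannyl)methanol, CCCC[Sn](CCCC)(CCCC)CO
Why: Stille cross-coupling of the enol triflate with the hydroxymethyl stannane (chloride from LiCl keeps the palladium intermediate reactive toward transmetalation) brings in C15 at the alcohol oxidation level with the alkene fixed at C3=C4.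

**Step 7**
Reactants: 12 methyl (2R,4aR,8aR)-8-(hydroxymethyl)-4a-methyl-1,2,3,4,4a,5,6,8a-octahydronaphthalene-2-carboxylate
Product: 14 [(4aR,7R,8aR)-7-ethynyl-4a-methyl-3,4,4a,5,6,7,8,8a-octahydronaphthalen-1-yl]methanol, via hydroxy aldehyde 13 (not isolated)
Conditions: i-Bu2AlH (2.2 equiv), CH2Cl2, −78 °C; then MeOH, K2CO3 (3 equiv), dimethyl (1-diazo-2-oxopropyl)phosphonate (1.5 equiv), −78 °C to rt; Rochelle salt work-up
Reagents that add atoms: dimethyl (1-diazo-2-oxopropyl)phosphonate, COP(=O)(OC)C(=[N+]=[N-])C(C)=O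
Why: i-Bu2AlH at −78 °C stops at the aluminium hemiacetal after the alkoxide has formed at C15, methanol then frees aldehyde 13 and the Ohira–Bestmann reagent (Seyferth–Gilbert homologation) converts it in the same pot into the alkyne; C7 is equatorial, the favoured configuration also for the aldehyde, and is expected to hold.

**Step 8**
Reactants: 14 [(4aR,7R,8aR)-7-ethynyl-4a-methyl-3,4,4a,5,6,7,8,8a-octahydronaphthalen-1-yl]methanol
Product: 15 methyl 2-[(2R,4aR,8aR)-8-(hydroxymethyl)-4a-methyl-1,2,3,4,4a,5,6,8a-octahydronaphthalen-2-yl]prop-2-enoate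
Conditions: Pd(OAc)2 (2 mol %), 2-(diphenylphosphino)pyridine (8 mol %), MeSO3H (5 mol %), CO (20 bar), MeOH, 45 °C
Reagents that add atoms: carbon monoxide, [C-]#[O+]; methanol, CO
Why: The same palladium-hydride Markovnikov methoxycarbonylation as in step 3 converts the ethynyl group on C7 into the C11(=CH2)–CO2CH3 unit in one step, the internal carbon taking the ester, and no stereocentre is touched.

**Step 9**
Reactants: 15 methyl 2-[(2R,4aR,8aR)-8-(hydroxymethyl)-4a-methyl-1,2,3,4,4a,5,6,8a-octahydronaphthalen-2-yl]prop-2-enoate; 16 (2E)-3-(4-hydroxyphenyl)prop-2-enoic acid (p-coumaric acid)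
Product: 17 methyl 2-[(2R,4aR,8aR)-8-({[(2E)-3-(4-hydroxyphenyl)prop-2-enoyl]oxy}methyl)-4a-methyl-1,2,3,4,4a,5,6,8a-octahydronaphthalen-2-yl]prop-2-enoate (CNP0161949.1)
Conditions: PPh3 (1.3 equiv), diisopropyl azodicarboxylate (1.3 equiv), THF, 0 °C to rt
Reagents that add atoms: none
Why: Mitsunobu esterification: the carboxylic acid, far more acidic than the phenol, protonates the betaine and its carboxylate displaces the primary allylic oxyphosphonium group at C15 (SN2, no stereocentre involved), so the phenol needs no protection and the E-cinnamate geometry is carried over.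

**Compound list**

1 | 3-ethoxycyclohex-2-en-1-one | CCOC1=CC(=O)CCC1 | starting material
2 | (4-bromobut-1-yn-1-yl)trimethylsilane | C[Si](C)(C)C#CCCBr | starting material
3 | [4-(trimethylsilyl)but-3-yn-1-yl]magnesium bromide | C[Si](C)(C)C#CCC[Mg]Br | intermediate (not isolated)
4 | 3-ethoxy-1-[4-(trimethylsilyl)but-3-yn-1-yl]cyclohex-2-en-1-ol (racemic, formed as its magnesium alkoxide) | CCOC1=CC(O)(CCC#C[Si](C)(C)C)CCC1 | intermediate (not isolated)
5 | 3-[4-(trimethylsilyl)but-3-yn-1-yl]cyclohex-2-en-1-one | C[Si](C)(C)C#CCCC1=CC(=O)CCC1 | intermediate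
6 | 3-(but-3-yn-1-yl)cyclohex-2-en-1-one | C#CCCC1=CC(=O)CCC1 | intermediate
7 | methyl 2-methylidene-4-(3-oxocyclohex-1-en-1-yl)butanoate | C=C(CCC1=CC(=O)CCC1)C(=O)OC | intermediate
8 | methyl 4-[(1R)-3-[(dimethylalumanyl)oxy]-1-methylcyclohex-2-en-1-yl]-2-methylidenebutanoate | C=C(CC[C@@]1(C)CCCC(O[Al](C)C)=C1)C(=O)OC | intermediate (not isolated)
9 | methyl 2-methylidene-4-[(1R)-1-methyl-3-oxocyclohexyl]butanoate | C=C(CC[C@@]1(C)CCCC(=O)C1)C(=O)OC | intermediate (not isolated)
10 | methyl (2R,4aR,8aR)-4a-methyl-8-oxodecahydronaphthalene-2-carboxylate | COC(=O)[C@@H]1CC[C@@]2(C)CCCC(=O)[C@@H]2C1 | intermediate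
11 | methyl (2R,4aR,8aR)-4a-methyl-8-[(trifluoromethanesulfonyl)oxy]-1,2,3,4,4a,5,6,8a-octahydronaphthalene-2-carboxylate | COC(=O)[C@@H]1CC[C@@]2(C)CCC=C(OS(=O)(=O)C(F)(F)F)[C@@H]2C1 | intermediate
12 | methyl (2R,4aR,8aR)-8-(hydroxymethyl)-4a-methyl-1,2,3,4,4a,5,6,8a-octahydronaphthalene-2-carboxylate | COC(=O)[C@@H]1CC[C@@]2(C)CCC=C(CO)[C@@H]2C1 | intermediate
13 | (2R,4aR,8aR)-8-(hydroxymethyl)-4a-methyl-1,2,3,4,4a,5,6,8a-octahydronaphthalene-2-carbaldehyde | O=C[C@@H]1CC[C@@]2(C)CCC=C(CO)[C@@H]2C1 | intermediate (not isolated)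
14 | [(4aR,7R,8aR)-7-ethynyl-4a-methyl-3,4,4a,5,6,7,8,8a-octahydronaphthalen-1-yl]methanol | C#C[C@@H]1CC[C@@]2(C)CCC=C(CO)[C@@H]2C1 | intermediate
15 | methyl 2-[(2R,4aR,8aR)-8-(hydroxymethyl)-4a-methyl-1,2,3,4,4a,5,6,8a-octahydronaphthalen-2-yl]prop-2-enoate | C=C(C(=O)OC)[C@@H]1CC[C@@]2(C)CCC=C(CO)[C@@H]2C1 | intermediate
16 | (2E)-3-(4-hydroxyphenyl)prop-2-enoic acid | OC(=O)/C=C/c1ccc(O)cc1 | starting material
17 | methyl 2-[(2R,4aR,8aR)-8-({[(2E)-3-(4-hydroxyphenyl)prop-2-enoyl]oxy}methyl)-4a-methyl-1,2,3,4,4a,5,6,8a-octahydronaphthalen-2-yl]prop-2-enoate | C=C(C(=O)OC)[C@@H]1CC[C@@]2(C)CCC=C(COC(=O)/C=C/c3ccc(O)cc3)[C@@H]2C1 | target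

**Totals**

Total step count: 9. Longest linear sequence: 9 steps (1 to 17); 2 and 16 are bought.

**Steps most likely to fail**

Step 4. Three processes may interfere. Methyl may be transferred to the acrylate, or face selection may be eroded, because the ester arm binds aluminium or copper. Ring closure may be slow in the presence of aluminium methoxides. During the equilibration the C3 enolate may be acylated by the ester of a cis-fused epimer (Claisen-type), and the trans/cis preference at C5 may be only moderate. The fallback separates the enantioselective step from the acrylate and sets out from 5. Conjugate methylation of 5 under the same copper/phosphoramidite conditions (AlMe3, Et2O, −30 °C) gives (3R)-3-methyl-3-[4-(trimethylsilyl)but-3-yn-1-yl]cyclohexan-1-one F1. K2CO3 in MeOH gives (3R)-3-(but-3-yn-1-yl)-3-methylcyclohexan-1-one F2. The alkyne methoxycarbonylation of step 3 then gives 9, isolated this time. Catalytic NaOMe in MeOH, free of aluminium salts and with the base amount limited, closes ring B and equilibrates C5 and C7. The route is rejoined at 10.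

Step 8. Palladium hydride may insert with the wrong regiochemistry, giving the linear ester. Under the acidic conditions it may also ionise or isomerise the allylic alcohol and move the C3=C4 double bond. The fallback sets out from 14 and builds the acrylate under basic conditions from a methyl ketone. Markovnikov hydration (Ph3PAuNTf2, monovalent gold, aqueous dioxane) gives 1-[(2R,4aR,8aR)-8-(hydroxymethyl)-4a-methyl-1,2,3,4,4a,5,6,8a-octahydronaphthalen-2-yl]ethan-1-one F5. Silylation (t-BuMe2SiCl, imidazole) gives its tert-butyldimethylsilyl ether F6. Kinetic enolisation on the methyl side (KN(SiMe3)2, PhNTf2, −78 °C) gives the 1,1-disubstituted enol triflate F7. Methoxycarbonylation (Pd(OAc)2, 1,3-bis(diphenylphosphino)propane, CO 1 bar, MeOH, Et3N, DMF) gives the silyl ether of 15, F8. Bu4NF buffered with AcOH removes the silyl group, and the route is rejoined at 15.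

Step 7. The ester may be over-reduced to the primary alcohol in the presence of the C15 alkoxide, and the C7 aldehyde may epimerise in basic methanol before it is homologated. The fallback changes the order and uses an aprotic homologation; it sets out from 11, which has no free hydroxyl. i-Bu2AlH (1.1 equiv, −78 °C) gives (2R,4aR,8aR)-4a-methyl-8-[(trifluoromethanesulfonyl)oxy]-1,2,3,4,4a,5,6,8a-octahydronaphthalene-2-carbaldehyde F3, isolated cold. Colvin rearrangement with lithiated Me3SiCHN2 (LiN(i-Pr)2, THF, −78 °C to rt) gives (4aS,7R,8aR)-7-ethynyl-4a-methyl-3,4,4a,5,6,7,8,8a-octahydronaphthalen-1-yl trifluoromethanesulfonate F4. The Stille hydroxymethylation of step 6 then rejoins the route at 14.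

**Further compounds**

F1 | step 4 | (3R)-3-methyl-3-[4-(trimethylsilyl)but-3-yn-1-yl]cyclohexan-1-one | C[Si](C)(C)C#CCC[C@@]1(C)CCCC(=O)C1
F2 | step 4 | (3R)-3-(but-3-yn-1-yl)-3-methylcyclohexan-1-one | C#CCC[C@@]1(C)CCCC(=O)C1
F3 | step 7 | (2R,4aR,8aR)-4a-methyl-8-[(trifluoromethanesulfonyl)oxy]-1,2,3,4,4a,5,6,8a-octahydronaphthalene-2-carbaldehyde | O=C[C@@H]1CC[C@@]2(C)CCC=C(OS(=O)(=O)C(F)(F)F)[C@@H]2C1
F4 | step 7 | (4aS,7R,8aR)-7-ethynyl-4a-methyl-3,4,4a,5,6,7,8,8a-octahydronaphthalen-1-yl trifluoromethanesulfonate | C#C[C@@H]1CC[C@@]2(C)CCC=C(OS(=O)(=O)C(F)(F)F)[C@@H]2C1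
F5 | step 8 | 1-[(2R,4aR,8aR)-8-(hydroxymethyl)-4a-methyl-1,2,3,4,4a,5,6,8a-octahydronaphthalen-2-yl]ethan-1-one | CC(=O)[C@@H]1CC[C@@]2(C)CCC=C(CO)[C@@H]2C1
F6 | step 8 | 1-[(2R,4aR,8aR)-8-({[tert-butyl(dimethyl)silyl]oxy}methyl)-4a-methyl-1,2,3,4,4a,5,6,8a-octahydronaphthalen-2-yl]ethan-1-one | CC(=O)[C@@H]1CC[C@@]2(C)CCC=C(CO[Si](C)(C)C(C)(C)C)[C@@H]2C1
F7 | step 8 | 1-[(2R,4aR,8aR)-8-({[tert-butyl(dimethyl)silyl]oxy}methyl)-4a-methyl-1,2,3,4,4a,5,6,8a-octahydronaphthalen-2-yl]ethenyl trifluoromethanesulfonate | C=C(OS(=O)(=O)C(F)(F)F)[C@@H]1CC[C@@]2(C)CCC=C(CO[Si](C)(C)C(C)(C)C)[C@@H]2C1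
F8 | step 8 | methyl 2-[(2R,4aR,8aR)-8-({[tert-butyl(dimethyl)silyl]oxy}methyl)-4a-methyl-1,2,3,4,4a,5,6,8a-octahydronaphthalen-2-yl]prop-2-enoate | C=C(C(=O)OC)[C@@H]1CC[C@@]2(C)CCC=C(CO[Si](C)(C)C(C)(C)C)[C@@H]2C1
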